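**Plan**

1. Retrosynthesis (central ring: C1 O-hydroxybutanoyl, C2 OH, C3 aryl, C4 O-phenylpropanoyl, C5 OH, C6 aryl): the benzyl ethers are cut first, then the O4–acyl bond (acylation), the C1–O bond (Baeyer–Villiger oxidation of a C1 aryl ketone), and last the ring bonds C1–C2 and C5–C6.
2. Enabling feature: in the fully substituted central ring the free hydroxyls on C2 and C5 are para and so are the aryl groups on C3 and C6. This is the hydroquinone that a 2-silyloxyfuran leaves at its C2 and C5 after [4+2] addition to an alkyne and opening of the oxygen bridge; C2–C5 and the C5 oxygen come from the furan, C1 and C6 from an aryl ynone that already carries the chain.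
3. Forward: a Dieckmann condensation closes the furanone ring of a 3-aryltetronic acid, which becomes the 4-MOM-oxy-2-silyloxyfuran; the ynone is joined from a Weinreb amide and an aryl acetylide; the cycloaddition/aromatisation then closes the central benzene ring.
4. Endgame: silyl-to-benzyl exchange, Baeyer–Villiger oxidation with retention of the chain, MOM removal, O4 acylation, global hydrogenolysis.
5. Stereochemistry: the single S centre is bought as ethyl (S)-3-hydroxybutanoate; it stays β to a carbonyl group throughout and none of its bonds is touched.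

Key step: step 7

Remark: central-ring positions C1–C6 correspond to terphenyl locants 2', 3', 4', 5', 6', 1'; if the silyl group of the cycloadduct ends up on O5 instead of O2, the benzyl exchange that follows gives the same bis(benzyl ether), so nothing downstream depends on it.

**Route**

Step 1
Reactants: 1 methyl 2-[4-(benzyloxy)phenyl]acetate; 2 methyl glycolate
Product: 4 3-[4-(benzyloxy)phenyl]-4-hydroxyfuran-2(5H)-one, via glycolate ester 3 (not isolated)
Conditions: KOtBu (2.2 equiv), DMF, 0 °C → rt; then 1 M HCl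
Reagents that add atoms: none
Why: Tandem transesterification–Dieckmann condensation, in which the potassium alkoxide of 2 exchanges into the ester of 1 to give 3, whose benzylic CH2 is deprotonated and closes the five-membered ring onto the glycolate ester, the stable tetronate anion driving the sequence forward until acidification.

Step 2
Reactants: 4 3-[4-(benzyloxy)phenyl]-4-hydroxyfuran-2(5H)-one
Product: 5 3-[4-(benzyloxy)phenyl]-4-(methoxymethoxy)furan-2(5H)-one
Conditions: MOMCl (1.2 equiv), iPr2NEt (1.5 equiv), CH2Cl2, 0 °C → rt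
Reagents that add atoms: chloromethyl methyl ether, COCCl
Why: O-Alkylation of the vinylogous acid with the hard electrophile MOMCl under amine base should take place at the C4 oxygen and give the conjugated 4-alkoxybutenolide, a standard protection of tetronic acids.

Step 3
Reactants: 5 3-[4-(benzyloxy)phenyl]-4-(methoxymethoxy)furan-2(5H)-one
Product: 6 3-[4-(benzyloxy)phenyl]-2-(tert-butyldimethylsilyloxy)-4-(methoxymethoxy)furan
Conditions: Et3N (2.0 equiv), TBSOTf (1.2 equiv), CH2Cl2, 0 °C; evaporation, pentane extraction and filtration under Ar, no aqueous work-up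
Reagents that add atoms: tert-butyldimethylsilyl trifluoromethanesulfonate, CC(C)(C)[Si](C)(C)OS(=O)(=O)C(F)(F)F
Why: Soft enolisation, in which silylation of the lactone carbonyl oxygen and removal of a C5 proton by Et3N aromatise the butenolide to the 2-silyloxyfuran, is the usual way to such dienes, and the excess amine keeps the silyl triflate from attacking the acetal.

Step 4
Reactants: 7 ethyl (S)-3-hydroxybutanoate
Product: 8 ethyl (S)-3-(benzyloxy)butanoate
Conditions: BnOC(=NH)CCl3 (1.5 equiv), TfOH (5 mol %), CH2Cl2/cyclohexane, 0 °C → rt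
Reagents that add atoms: benzyl 2,2,2-trichloroacetimidate, N=C(OCc1ccccc1)C(Cl)(Cl)Cl
Why: Acid-catalysed benzylation with the trichloroacetimidate alkylates the hydroxyl oxygen without base, so the β-hydroxy ester neither eliminates nor undergoes retro-aldol cleavage, and the C–O bond at the stereocentre, hence the S configuration, is untouched.

Step 5
Reactants: 8 ethyl (S)-3-(benzyloxy)butanoate
Product: 9 (S)-3-(benzyloxy)-N-methoxy-N-methylbutanamide
Conditions: MeNH(OMe)·HCl (1.5 equiv), iPrMgCl (3.0 equiv), THF, −20 → 0 °C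
Reagents that add atoms: N,O-dimethylhydroxylamine hydrochloride, CNOC.Cl
Why: Direct aminolysis of the ester by the magnesium amide ClMgN(OMe)Me formed in the flask is a standard route to Weinreb amides and runs at low temperature, where β-elimination of the benzyloxy group should not compete.

Step 6
Reactants: 9 (S)-3-(benzyloxy)-N-methoxy-N-methylbutanamide; 10 1-(benzyloxy)-4-ethynylbenzene
Product: 12 (S)-5-(benzyloxy)-1-[4-(benzyloxy)phenyl]hex-1-yn-3-one, via lithium acetylide 11 (not isolated)
Conditions: 10 (1.3 equiv), n-BuLi (1.25 equiv), THF, −78 °C; then 9, −78 → 0 °C; sat. aq NH4Cl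
Reagents that add atoms: none
Why: Weinreb ketone synthesis, in which the lithium acetylide adds once to the amide and the chelated tetrahedral intermediate holds until the quench, so the base-sensitive β-benzyloxy ynone is released only when no acetylide is left.

Step 7
Reactants: 6 3-[4-(benzyloxy)phenyl]-2-(tert-butyldimethylsilyloxy)-4-(methoxymethoxy)furan; 12 (S)-5-(benzyloxy)-1-[4-(benzyloxy)phenyl]hex-1-yn-3-one
Product: 14 (S)-3-(benzyloxy)-1-[4,4''-bis(benzyloxy)-3'-(tert-butyldimethylsilyloxy)-6'-hydroxy-5'-(methoxymethoxy)-[1,1':4',1''-terphenyl]-2'-yl]butan-1-one, via oxanorbornadiene 13 (not isolated)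
Conditions: 6 (1.5 equiv), toluene (0.5 M), 100 °C, sealed tube, Ar
Reagents that add atoms: none
Why: This is a Diels–Alder cycloaddition followed by ring-opening aromatisation, the known behaviour of 2-silyloxyfurans towards acetylenic ketones and esters, applied here to a more highly substituted pair. The diene C2=C3–C4=C5 of 6 carries donors at C2 and C4 like a cyclic 1,3-dioxygenated butadiene and adds the acceptor alkyne of 12 in a concerted but asynchronous [4+2] process, in which the bond from furan C5 to the aryl-bearing β-carbon of the ynone runs ahead of the bond from furan C2 to the acyl-bearing α-carbon; a stepwise vinylogous Mukaiyama–Michael addition followed by closure onto the silyloxycarbenium ion would lead to the same 7-oxanorbornadiene 13. In 13 the bridgehead ketal carbon bearing the silyloxy group ionises with cleavage of its bond to the bridging oxygen, and transfer of the other bridgehead proton to that oxygen aromatises the ring, so the former furan oxygen becomes the C5 phenol para to the C2 silyl ether. The central benzene ring is thus closed by intermolecular [4+2] cycloaddition that forms C1–C2 and C5–C6, not by cyclisation of a chain. No stereocentre is created in 14, because the two bridgehead centres of 13 are erased on aromatisation and the remote S centre is a spectator. The selectivity needed is regiochemical (aryl groups para, acyl group next to the silyloxy carbon), and it is secured because the 2-silyloxy and 4-alkoxy donors both make furan C5 the nucleophilic terminus while the ketone makes the aryl-substituted alkyne carbon the electrophilic one, so the polarisations match in one orientation only.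

Step 8
Reactants: 14 (S)-3-(benzyloxy)-1-[4,4''-bis(benzyloxy)-3'-(tert-butyldimethylsilyloxy)-6'-hydroxy-5'-(methoxymethoxy)-[1,1':4',1''-terphenyl]-2'-yl]butan-1-one
Product: 17 (S)-3-(benzyloxy)-1-[3',4,4'',6'-tetrakis(benzyloxy)-5'-(methoxymethoxy)-[1,1':4',1''-terphenyl]-2'-yl]butan-1-one, via C5-benzyl ether 15 (not isolated), via C2-phenol 16 (not isolated)
Conditions: BnBr (3 equiv), K2CO3 (2 equiv), DMF, rt, Ar; then CsF (2 equiv), rt → 40 °C
Reagents that add atoms: benzyl bromide, BrCc1ccccc1
Why: Williamson benzylation of the free C5 phenol, followed by fluoride cleavage of the aryl silyl ether with benzyl bromide present to trap the C2 phenoxide as it forms, avoids the oxidation-prone free hydroquinone and converges any O2/O5 silyl isomers of 14 on one product under bases mild enough for the β-benzyloxy ketone.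

Step 9
Reactants: 17 (S)-3-(benzyloxy)-1-[3',4,4'',6'-tetrakis(benzyloxy)-5'-(methoxymethoxy)-[1,1':4',1''-terphenyl]-2'-yl]butan-1-one
Product: 18 3',4,4'',6'-tetrakis(benzyloxy)-5'-(methoxymethoxy)-[1,1':4',1''-terphenyl]-2'-yl (S)-3-(benzyloxy)butanoate
Conditions: mCPBA (3 equiv), CH2Cl2, 0 °C → rt
Reagents that add atoms: 3-chloroperbenzoic acid, O=C(OO)c1cccc(Cl)c1
Why: Baeyer–Villiger oxidation, in which the electron-rich, doubly ortho-substituted aryl group (oxygen donors ortho and para) should migrate from the peracid adduct in preference to the primary alkyl carbon, gives the aryl ester with the chain and its stereocentre intact, as is usual for oxygenated aryl alkyl ketones.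

Step 10
Reactants: 18 3',4,4'',6'-tetrakis(benzyloxy)-5'-(methoxymethoxy)-[1,1':4',1''-terphenyl]-2'-yl (S)-3-(benzyloxy)butanoate
Product: 19 3',4,4'',6'-tetrakis(benzyloxy)-5'-hydroxy-[1,1':4',1''-terphenyl]-2'-yl (S)-3-(benzyloxy)butanoate
Conditions: ZnBr2 (1.5 equiv), n-PrSH (3 equiv), CH2Cl2, 0 °C, 10 min
Reagents that add atoms: none
Why: Lewis-acid activation of the acetal by ZnBr2 with capture of the methoxymethyl cation by the thiol cleaves aryl MOM ethers within minutes, leaves benzyl ethers and aryl esters alone and keeps formaldehyde equivalents away from the electron-rich rings.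

Step 11
Reactants: 19 3',4,4'',6'-tetrakis(benzyloxy)-5'-hydroxy-[1,1':4',1''-terphenyl]-2'-yl (S)-3-(benzyloxy)butanoate; 20 3-phenylpropanoyl chloride
Product: 21 3',4,4'',6'-tetrakis(benzyloxy)-5'-[(3-phenylpropanoyl)oxy]-[1,1':4',1''-terphenyl]-2'-yl (S)-3-(benzyloxy)butanoate
Conditions: 20 (1.5 equiv), Et3N (2 equiv), 4-(dimethylamino)pyridine (0.1 equiv), CH2Cl2, 0 °C → rt
Reagents that add atoms: none
Why: Acylation of the only free hydroxyl with the acid chloride under nucleophilic catalysis is a standard esterification, and because both neighbours of the existing C1 ester are blocked (C2 benzyl ether, C6 aryl) no acyl migration can take place.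

Step 12
Reactants: 21 3',4,4'',6'-tetrakis(benzyloxy)-5'-[(3-phenylpropanoyl)oxy]-[1,1':4',1''-terphenyl]-2'-yl (S)-3-(benzyloxy)butanoate
Product: 22 3',4,4'',6'-tetrahydroxy-5'-[(3-phenylpropanoyl)oxy]-[1,1':4',1''-terphenyl]-2'-yl (S)-3-hydroxybutanoate
Conditions: H2 (1 atm), Pd(OH)2/C, EtOAc/THF, rt; filtration under Ar
Reagents that add atoms: none
Why: Catalytic hydrogenolysis should cleave the four aryl benzyl ethers and the secondary alkyl benzyl ether under neutral conditions in a non-nucleophilic solvent, so the two aryl esters neither transesterify nor migrate to the phenols set free next to them.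

**Compound list**

1 | methyl 2-[4-(benzyloxy)phenyl]acetate | COC(=O)Cc1ccc(OCc2ccccc2)cc1 | starting material
2 | methyl glycolate (methyl 2-hydroxyacetate) | COC(=O)CO | starting material
3 | methyl 2-({2-[4-(benzyloxy)phenyl]acetyl}oxy)acetate | COC(=O)COC(=O)Cc1ccc(OCc2ccccc2)cc1 | intermediate (not isolated)
4 | 3-[4-(benzyloxy)phenyl]-4-hydroxyfuran-2(5H)-one | O=C1OCC(O)=C1c1ccc(OCc2ccccc2)cc1 | intermediate
5 | 3-[4-(benzyloxy)phenyl]-4-(methoxymethoxy)furan-2(5H)-one | COCOC1=C(c2ccc(OCc3ccccc3)cc2)C(=O)OC1 | intermediate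
6 | 3-[4-(benzyloxy)phenyl]-2-(tert-butyldimethylsilyloxy)-4-(methoxymethoxy)furan | COCOc1coc(O[Si](C)(C)C(C)(C)C)c1-c1ccc(OCc2ccccc2)cc1 | intermediate
7 | ethyl (S)-3-hydroxybutanoate | CCOC(=O)C[C@H](C)O | starting material
8 | ethyl (S)-3-(benzyloxy)butanoate | CCOC(=O)C[C@H](C)OCc1ccccc1 | intermediate
9 | (S)-3-(benzyloxy)-N-methoxy-N-methylbutanamide | CON(C)C(=O)C[C@H](C)OCc1ccccc1 | intermediate
10 | 1-(benzyloxy)-4-ethynylbenzene | C#Cc1ccc(OCc2ccccc2)cc1 | starting material
11 | lithium [4-(benzyloxy)phenyl]acetylide | [Li]C#Cc1ccc(OCc2ccccc2)cc1 | intermediate (not isolated)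
12 | (S)-5-(benzyloxy)-1-[4-(benzyloxy)phenyl]hex-1-yn-3-one | C[C@H](OCc1ccccc1)CC(=O)C#Cc1ccc(OCc2ccccc2)cc1 | intermediate
13 | (S)-3-(benzyloxy)-1-{3,6-bis[4-(benzyloxy)phenyl]-1-(tert-butyldimethylsilyloxy)-5-(methoxymethoxy)-7-oxabicyclo[2.2.1]hepta-2,5-dien-2-yl}butan-1-one (both bridgehead diastereomers) | C[C@H](OCc1ccccc1)CC(=O)C1=C(c2ccc(OCc3ccccc3)cc2)C2OC1(O[Si](C)(C)C(C)(C)C)C(c1ccc(OCc3ccccc3)cc1)=C2OCOC | intermediate (not isolated)
14 | (S)-3-(benzyloxy)-1-[4,4''-bis(benzyloxy)-3'-(tert-butyldimethylsilyloxy)-6'-hydroxy-5'-(methoxymethoxy)-[1,1':4',1''-terphenyl]-2'-yl]butan-1-one (C1 acyl, C2 OTBS, C3 aryl, C4 OMOM, C5 OH, C6 aryl) | C[C@H](OCc1ccccc1)CC(=O)c1c(O[Si](C)(C)C(C)(C)C)c(-c2ccc(OCc3ccccc3)cc2)c(OCOC)c(O)c1-c1ccc(OCc2ccccc2)cc1 | intermediate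
15 | (S)-3-(benzyloxy)-1-[4,4'',6'-tris(benzyloxy)-3'-(tert-butyldimethylsilyloxy)-5'-(methoxymethoxy)-[1,1':4',1''-terphenyl]-2'-yl]butan-1-one (C2 OTBS, C5 OBn) | C[C@H](OCc1ccccc1)CC(=O)c1c(O[Si](C)(C)C(C)(C)C)c(-c2ccc(OCc3ccccc3)cc2)c(OCOC)c(OCc2ccccc2)c1-c1ccc(OCc2ccccc2)cc1 | intermediate (not isolated)
16 | (S)-3-(benzyloxy)-1-[4,4'',6'-tris(benzyloxy)-3'-hydroxy-5'-(methoxymethoxy)-[1,1':4',1''-terphenyl]-2'-yl]butan-1-one (C2 OH, C5 OBn; present as its cesium phenoxide) | C[C@H](OCc1ccccc1)CC(=O)c1c(O)c(-c2ccc(OCc3ccccc3)cc2)c(OCOC)c(OCc2ccccc2)c1-c1ccc(OCc2ccccc2)cc1 | intermediate (not isolated)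
17 | (S)-3-(benzyloxy)-1-[3',4,4'',6'-tetrakis(benzyloxy)-5'-(methoxymethoxy)-[1,1':4',1''-terphenyl]-2'-yl]butan-1-one (C2 OBn, C5 OBn) | C[C@H](OCc1ccccc1)CC(=O)c1c(OCc2ccccc2)c(-c2ccc(OCc3ccccc3)cc2)c(OCOC)c(OCc2ccccc2)c1-c1ccc(OCc2ccccc2)cc1 | intermediate
18 | 3',4,4'',6'-tetrakis(benzyloxy)-5'-(methoxymethoxy)-[1,1':4',1''-terphenyl]-2'-yl (S)-3-(benzyloxy)butanoate | C[C@H](OCc1ccccc1)CC(=O)Oc1c(OCc2ccccc2)c(-c2ccc(OCc3ccccc3)cc2)c(OCOC)c(OCc2ccccc2)c1-c1ccc(OCc2ccccc2)cc1 | intermediate
19 | 3',4,4'',6'-tetrakis(benzyloxy)-5'-hydroxy-[1,1':4',1''-terphenyl]-2'-yl (S)-3-(benzyloxy)butanoate | C[C@H](OCc1ccccc1)CC(=O)Oc1c(OCc2ccccc2)c(-c2ccc(OCc3ccccc3)cc2)c(O)c(OCc2ccccc2)c1-c1ccc(OCc2ccccc2)cc1 | intermediate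
20 | 3-phenylpropanoyl chloride | O=C(Cl)CCc1ccccc1 | starting material
21 | 3',4,4'',6'-tetrakis(benzyloxy)-5'-[(3-phenylpropanoyl)oxy]-[1,1':4',1''-terphenyl]-2'-yl (S)-3-(benzyloxy)butanoate | C[C@H](OCc1ccccc1)CC(=O)Oc1c(OCc2ccccc2)c(-c2ccc(OCc3ccccc3)cc2)c(OC(=O)CCc2ccccc2)c(OCc2ccccc2)c1-c1ccc(OCc2ccccc2)cc1 | intermediate
22 | 3',4,4'',6'-tetrahydroxy-5'-[(3-phenylpropanoyl)oxy]-[1,1':4',1''-terphenyl]-2'-yl (S)-3-hydroxybutanoate (CNP0296884.1) | C[C@H](O)CC(=O)Oc1c(O)c(-c2ccc(O)cc2)c(OC(=O)CCc2ccccc2)c(O)c1-c1ccc(O)cc1 | target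

**Step count**

Total: 12 steps. Longest linear sequence: 9 steps (steps 1–3 and 7–12; the ynone branch, steps 4–6 and 7–12, is equally long).

**Steps most likely to fail**

Step 7. The internal aryl ynone may react more slowly than the silyloxyfuran decomposes, or bonding may stop after the first C–C bond (vinylogous Michael addition without ring closure), so that no benzene ring forms. The fallback gives up the cycloaddition and assembles the terphenyl by twofold cross-coupling; it sets out from ester 8 and comes back at phenol 19. Tetrabromo-1,4-benzoquinone and NaOBn (BnOH, NaH, THF, 0 °C) should give 2,5-bis(benzyloxy)-3,6-dibromo-1,4-benzoquinone F1 by twofold addition–elimination. Twofold Suzuki coupling of F1 with 4-(benzyloxy)phenylboronic acid (Pd(PPh3)4, K2CO3, dioxane/H2O, 80 °C) gives 2,5-bis(benzyloxy)-3,6-bis[4-(benzyloxy)phenyl]-1,4-benzoquinone F2. Reduction with Na2S2O4 (THF/H2O) gives 2,5-bis(benzyloxy)-3,6-bis[4-(benzyloxy)phenyl]benzene-1,4-diol F3, in which O1 and O4 are free and O2 and O5 are benzylated. Ester 8 is saponified (LiOH, THF/H2O, 0 °C) to (S)-3-(benzyloxy)butanoic acid F4. Monoacylation of the twofold-symmetric diol F3 with one equivalent of F4 (DCC, 4-(dimethylamino)pyridine, CH2Cl2) gives 19 after separation from diester and unreacted diol, which is recycled; steps 11 and 12 follow unchanged.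

Step 9. The peracid may add too slowly to the twisted, doubly ortho-substituted ketone, the CH2 group may migrate in competition with the aryl group, or the peracid may attack the electron-rich rings. The fallback carries C1 through the cycloaddition as an aldehyde, for which the peracid oxidation is easy, and attaches the chain afterwards by esterification; it sets out from furan 6 and acetylide 11 and comes back at ester 18. Acetylide 11 is formylated with DMF (THF, −78 °C → rt, then aqueous KH2PO4) to 3-[4-(benzyloxy)phenyl]prop-2-ynal F5. Heating F5 with 6 as in step 7 should give, through the oxanorbornadiene carbaldehyde F6, the terphenyl carbaldehyde F7 (C1 CHO, C2 OTBS, C4 OMOM, C5 OH). Benzyl exchange as in step 8 leads through the C5 benzyl ether F8 and the C2 phenol F9 to the bis(benzyl ether) carbaldehyde F10. mCPBA (CH2Cl2, 0 °C) converts F10 into the aryl formate F11 by a Dakin-type Baeyer–Villiger oxidation with aryl migration, and K2CO3 in MeOH cleaves the formate to the C1 phenol F12. Esterification of F12 with acid F4, made from 8 as described for step 7 (DCC, 4-(dimethylamino)pyridine), gives 18.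

Step 12. Cleavage of the secondary alkyl benzyl ether may lag behind that of the aryl benzyl ethers, and during the longer exposure an acyl group may migrate to a neighbouring free phenol or the freed hydroquinone may oxidise. The fallback replaces hydrogenolysis by Lewis-acid debenzylation; it sets out from 21 and comes back at 22 and makes no new compound (F0). BCl3 with pentamethylbenzene as cation scavenger (CH2Cl2, −78 °C) cleaves aryl and alkyl benzyl ethers, spares esters at that temperature and keeps the medium acidic, where acyl migration is slow.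

**Further compounds**

F1 | step 7 | 2,5-bis(benzyloxy)-3,6-dibromo-1,4-benzoquinone | O=C1C(Br)=C(OCc2ccccc2)C(=O)C(Br)=C1OCc1ccccc1
F2 | step 7 | 2,5-bis(benzyloxy)-3,6-bis[4-(benzyloxy)phenyl]-1,4-benzoquinone | O=C1C(c2ccc(OCc3ccccc3)cc2)=C(OCc2ccccc2)C(=O)C(c2ccc(OCc3ccccc3)cc2)=C1OCc1ccccc1
F3 | step 7 | 2,5-bis(benzyloxy)-3,6-bis[4-(benzyloxy)phenyl]benzene-1,4-diol | Oc1c(-c2ccc(OCc3ccccc3)cc2)c(OCc2ccccc2)c(O)c(-c2ccc(OCc3ccccc3)cc2)c1OCc1ccccc1
F4 | step 7 | (S)-3-(benzyloxy)butanoic acid | C[C@H](OCc1ccccc1)CC(=O)O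
F5 | step 9 | 3-[4-(benzyloxy)phenyl]prop-2-ynal | O=CC#Cc1ccc(OCc2ccccc2)cc1
F6 | step 9 | 3,6-bis[4-(benzyloxy)phenyl]-1-(tert-butyldimethylsilyloxy)-5-(methoxymethoxy)-7-oxabicyclo[2.2.1]hepta-2,5-diene-2-carbaldehyde | O=CC1=C(c2ccc(OCc3ccccc3)cc2)C2OC1(O[Si](C)(C)C(C)(C)C)C(c1ccc(OCc3ccccc3)cc1)=C2OCOC
F7 | step 9 | 4,4''-bis(benzyloxy)-3'-(tert-butyldimethylsilyloxy)-6'-hydroxy-5'-(methoxymethoxy)-[1,1':4',1''-terphenyl]-2'-carbaldehyde | O=Cc1c(O[Si](C)(C)C(C)(C)C)c(-c2ccc(OCc3ccccc3)cc2)c(OCOC)c(O)c1-c1ccc(OCc2ccccc2)cc1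
F8 | step 9 | 4,4'',6'-tris(benzyloxy)-3'-(tert-butyldimethylsilyloxy)-5'-(methoxymethoxy)-[1,1':4',1''-terphenyl]-2'-carbaldehyde | O=Cc1c(O[Si](C)(C)C(C)(C)C)c(-c2ccc(OCc3ccccc3)cc2)c(OCOC)c(OCc2ccccc2)c1-c1ccc(OCc2ccccc2)cc1
F9 | step 9 | 4,4'',6'-tris(benzyloxy)-3'-hydroxy-5'-(methoxymethoxy)-[1,1':4',1''-terphenyl]-2'-carbaldehyde | O=Cc1c(O)c(-c2ccc(OCc3ccccc3)cc2)c(OCOC)c(OCc2ccccc2)c1-c1ccc(OCc2ccccc2)cc1
F10 | step 9 | 3',4,4'',6'-tetrakis(benzyloxy)-5'-(methoxymethoxy)-[1,1':4',1''-terphenyl]-2'-carbaldehyde | O=Cc1c(OCc2ccccc2)c(-c2ccc(OCc3ccccc3)cc2)c(OCOC)c(OCc2ccccc2)c1-c1ccc(OCc2ccccc2)cc1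
F11 | step 9 | 3',4,4'',6'-tetrakis(benzyloxy)-5'-(methoxymethoxy)-[1,1':4',1''-terphenyl]-2'-yl formate | O=COc1c(OCc2ccccc2)c(-c2ccc(OCc3ccccc3)cc2)c(OCOC)c(OCc2ccccc2)c1-c1ccc(OCc2ccccc2)cc1
F12 | step 9 | 3',4,4'',6'-tetrakis(benzyloxy)-5'-(methoxymethoxy)-[1,1':4',1''-terphenyl]-2'-ol | Oc1c(OCc2ccccc2)c(-c2ccc(OCc3ccccc3)cc2)c(OCOC)c(OCc2ccccc2)c1-c1ccc(OCc2ccccc2)cc1
F0 | step 12 | none | none
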